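All five stereocentres are traced to one meso compound. With the chain numbered C1 (lactone carbonyl) to C12 (methyl), C6–C11, two threo carbinols flanking the cis-2,5-disubstituted oxolane (ring A), is mirror-symmetric about the ring oxygen, and C5 is erythro to C6. Cutting C3–C4, the acyl–O5 bond of ring B and the C11 ester leads back to a C4/C5 epoxy alcohol and then to meso cis-2,5-bis(1-hydroxyallyl)oxolane, built stereospecifically by permanganate oxidative cyclisation of an E,E-1,5-diene. One titanium–tartrate epoxidation picks the C6 arm, closes the C4–C5 oxirane, sets C5 and thereby decides the handedness of C6, C7, C10 and C11.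

Key step: step 6

Remark: the target is read from its SMILES as 5R,6S,7R,10S,11S with a Z cinnamate; all intermediates keep the chain numbering C1–C12 (C13 is the vinyl carbon that is later excised), ring A is the oxolane, ring B the dihydropyranone, and L-(+)-DIPT is diisopropyl (2R,3R)-tartrate; where a CIP letter changes between intermediates only the priorities change, not the geometry.

Step 1
Reactants: 1 hexa-1,5-diene; 2 methyl acrylate
Product: 3 dimethyl (2E,6E)-octa-2,6-dienedioate
Conditions: [RuCl2(=CH-C6H4-2-OiPr)(H2IMes)] (second-generation Hoveyda–Grubbs catalyst, 2 mol %), 2 (6 equiv), CH2Cl2, 40 °C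
Reagents that add atoms: none
Why: Olefin cross-metathesis of a terminal alkene with an acrylate is product-selective and strongly E-selective, the 1,5-diene cannot ring-close, and homo-oligomers of 1 are recycled to 3 by secondary metathesis with the excess acrylate.

Step 2
Reactants: 3 dimethyl (2E,6E)-octa-2,6-dienedioate
Product: 4 dimethyl (2R,2'S)-2,2'-[(2S,5R)-oxolane-2,5-diyl]bis(2-hydroxyacetate) (meso; threo–cis–threo)
Conditions: KMnO4 (1.4 equiv), AcOH (3 equiv), acetone/H2O, −30 → −10 °C; aqueous Na2S2O5
Reagents that add atoms: potassium permanganate, [K+].[O-][Mn](=O)(=O)=O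
Why: Permanganate oxidative cyclisation of a 1,5-diene: permanganate adds [3+2] to one E-enoate and the cyclic manganate ester then adds to the second alkene within the same molecule, so each C=C receives two oxygens suprafacially (threo at C6/C7 and C10/C11 from the E geometry) and the tethered metal ester closes ring A cis, which makes the meso threo–cis–threo diol the only stereoisomer the mechanism allows.

Step 3
Reactants: 4 meso diol diester
Product: 5 (1S,1'R)-1,1'-[(2S,5R)-oxolane-2,5-diyl]di(ethane-1,2-diol) (meso tetraol)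
Conditions: NaBH4 (6 equiv), MeOH/THF, 0 °C → rt; acidic resin, evaporation from MeOH
Reagents that add atoms: none
Why: Borohydride reduction of α-hydroxy esters, which the neighbouring hydroxyl activates, gives both primary alcohols and leaves C6 and C11 as non-enolisable carbinols from here on.

Step 4
Reactants: 5 meso tetraol
Product: 7 (2S,5R)-2-[(2S)-oxiran-2-yl]-5-[(2R)-oxiran-2-yl]oxolane (meso bis-epoxide), via bis(primary tosylate) 6 (not isolated)
Conditions: TsCl (2.1 equiv), Bu2SnO (5 mol %), Et3N, MeCN, 0 °C → rt; then K2CO3, MeOH, 0 °C → rt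
Reagents that add atoms: none
Why: Stannylene-catalysed sulfonylation picks the primary hydroxyl of each terminal 1,2-diol and intramolecular Williamson etherification then closes both oxiranes by attack of the secondary alkoxide on CH2, so the C6–O and C11–O bonds are never broken and the meso configuration is retained.

Step 5
Reactants: 7 meso bis-epoxide
Product: 8 (1S,1'R)-1,1'-[(2S,5R)-oxolane-2,5-diyl]di(prop-2-en-1-ol) (meso cis-2,5-bis(1-hydroxyallyl)oxolane; threo at both arms; C6 is R, C11 is S)
Conditions: Me3S+ I− (6 equiv), n-BuLi (5.5 equiv), THF, −10 °C → rt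
Reagents that add atoms: trimethylsulfonium iodide, C[S+](C)C.[I-]
Why: Sulfonium-ylide homologation of a terminal epoxide to an allylic alcohol: the ylide opens each oxirane at CH2 and the β-alkoxy sulfonium intermediate loses dimethyl sulfide by ylide-mediated elimination, which adds C4 and C13 as =CH2 without touching the carbinol centres.

Step 6
Reactants: 8 meso cis-2,5-bis(1-hydroxyallyl)oxolane
Product: 9 (S)-[(2R)-oxiran-2-yl]{(2R,5S)-5-[(1S)-1-hydroxyprop-2-en-1-yl]oxolan-2-yl}methanol (C4/C5 epoxy alcohol; 5R,6S,7R,10S,11S)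
Conditions: Ti(OiPr)4 (1.0 equiv), L-(+)-DIPT (1.2 equiv), TBHP (1.5 equiv, anhydrous), 4 Å MS, CH2Cl2, −20 °C
Reagents that add atoms: tert-butyl hydroperoxide, CC(C)(C)OO
Why: The titanium–tartrate dimer exchanges isopropoxide for the C6 alkoxide of 8 and for tert-butyl peroxide and hands the distal peroxide oxygen to C4=C5 in one concerted, suprafacial step, so both C–O bonds form together and the oxirane closes as a three-membered ring by [2+1] oxygen-atom transfer without an open intermediate. The closest known reaction type is the Sharpless kinetic resolution of secondary 1-alken-3-ols, used here as an enantiotopic-group-selective epoxidation of a meso bis-allylic diol. C5 is the only new stereocentre and is reagent-controlled: the (R,R)-tartrate directs oxygen to the alkene face on which the C6 substituent (C7 of ring A) points away from the ligand, which should give 5R and the erythro C5/C6 pair. Two selectivities are needed, arm against arm and face against face, and one element secures both, because the (R)-carbinol C6 is the matched and its mirror-image (S)-carbinol C11 the mismatched partner of L-(+)-tartrate. Whatever is epoxidised at the C11 arm by mistake still offers its matched C6 vinyl carbinol and is oxidised again to a separable bis-epoxide, a self-correction expected to raise the enantiomeric purity of 9 with conversion. Fixing which arm reacts fixes the handedness of C6, C7, C10 and C11 at the same time.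

Step 7
Reactants: 9 epoxy alcohol
Product: 10 6,11-bis-O-(tert-butyldimethylsilyl) ether of 9 (5R,6S,7R,10S,11S)
Conditions: TBSCl (3 equiv), imidazole (5 equiv), DMF, 0 °C → rt
Reagents that add atoms: tert-butyldimethylsilyl chloride, CC(C)(C)[Si](C)(C)Cl
Why: Standard silylation of two secondary alcohols under mildly basic conditions that neither open the terminal epoxide nor let it migrate.

Step 8
Reactants: 10 bis-silyl ether
Product: 12 C12 primary alcohol (6,11-bis-O-TBS; C4/C5 epoxide; 11S), via C12 aldehyde 11 (not isolated)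
Conditions: O3, CH2Cl2/MeOH (3:1), NaHCO3, −78 °C; then NaBH4, −78 → 0 °C; NH4Cl
Reagents that add atoms: ozone, [O-][O+]=O
Why: Ozonolysis with reductive work-up: the vinyl group is the only C=C in 10 and the α-silyloxy aldehyde 11 is reduced in the same flask before it can epimerise at C11, which removes C13.

Step 9
Reactants: 12 C12 primary alcohol
Product: 13 C12 primary iodide (6,11-bis-O-TBS; C4/C5 epoxide; 11R by priority change)
Conditions: I2, PPh3, imidazole, CH2Cl2, 0 °C → rt
Reagents that add atoms: iodine, II
Why: Garegg–Samuelsson (Appel-type) iodination of a primary alcohol, buffered by imidazole so that the silyl ethers and the oxirane persist, as in the routine conversion of epoxy alcohols into epoxy iodides.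

Step 10
Reactants: 13 C12 primary iodide
Product: 14 C12 methyl compound (6,11-bis-O-TBS; C4/C5 epoxide; 5R,6S,7R,10S,11S)
Conditions: Bu3SnH, AIBN (cat.), toluene, 80 °C
Reagents that add atoms: none
Why: Radical-chain dehalogenation with Bu3SnH replaces C12–I by C12–H through a primary radical remote from the oxirane, which completes the vinyl-to-methyl trimming under neutral conditions that spare the epoxide as a hydride displacement would not.

Step 11
Reactants: 14 C12 methyl epoxide; 15 methyl propiolate
Product: 17 methyl 5-hydroxy-alk-2-ynoate (C1–C12 chain; 6,11-bis-O-TBS; 5R,6R,7R,10S,11S), via methyl 3-lithiopropiolate 16 (not isolated)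
Conditions: 15 (3 equiv), n-BuLi (3 equiv), THF, −78 °C; BF3·OEt2 (3 equiv); then 14, −78 °C; NH4Cl
Reagents that add atoms: none
Why: BF3-promoted alkynylation of a terminal epoxide (Yamaguchi–Hirao conditions): the lithium acetylide attacks the unsubstituted C4, so the C3–C4 bond forms while the C5–O bond and its configuration are kept and O5 emerges as the hydroxyl that later becomes the ring oxygen of ring B.

Step 12
Reactants: 17 bis-silyl hydroxy ynoate
Product: 19 5,6-O-isopropylidene ynoate with free 11-OH (5R,6S,7R,10S,11S), via triol 18 (not isolated)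
Conditions: CSA (1 equiv), MeOH, rt; evaporate; Me2C(OMe)2/acetone, CSA (cat.), 0 °C → rt; Et3N, silica (any mixed ketal at O11 is lost)
Reagents that add atoms: 2,2-dimethoxypropane, COC(C)(C)OC
Why: Acid methanolysis frees O6 and O11 without base (no conjugate addition of O6 to the ynoate) and ketalisation then engages the only vicinal diol, O5/O6, as a 1,3-dioxolane, which leaves O11 as the single free hydroxyl and so settles the O6/O11 differentiation by constitution and not by relative reactivity.

Step 13
Reactants: 19 acetonide alcohol; 20 3-(4-methoxyphenyl)prop-2-ynoic acid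
Product: 21 11-O-[3-(4-methoxyphenyl)propioloyl] ester of 19
Conditions: DCC (1.5 equiv), DMAP (0.1 equiv), CH2Cl2, 0 °C → rt
Reagents that add atoms: none
Why: Steglich esterification of the only free hydroxyl proceeds at oxygen with retention at C11, and carrying the cinnamate as an alkyne avoids Z/E scrambling during acylation.

Step 14
Reactants: 21 bis-alkynoate
Product: 22 (2Z)-enoate methyl ester carrying the (Z)-4-methoxycinnamate at O11 and the 5,6-acetonide
Conditions: H2 (1 atm), Pd/CaCO3 poisoned with Pb(OAc)2 (Lindlar catalyst), quinoline, EtOAc, rt, dark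
Reagents that add atoms: none
Why: Lindlar semi-hydrogenation adds H2 syn to both conjugated alkynes and so sets the C2=C3 and the cinnamate double bonds Z in one operation, while the ketal keeps O5 from lactonising or adding prematurely.

Step 15
Reactants: 22 Z,Z-diester acetonide
Product: 24 (1S)-1-[(2S,5R)-5-{(S)-hydroxy[(2R)-6-oxo-3,6-dihydro-2H-pyran-2-yl]methyl}oxolan-2-yl]ethyl (2Z)-3-(4-methoxyphenyl)prop-2-enoate (target), via dihydroxy diester 23 (not isolated)
Conditions: AcOH/H2O (4:1), 40 °C, dark; toluene azeotrope
Reagents that add atoms: none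
Why: Acid hydrolysis of the isopropylidene ketal releases O5 and O6, and O5, held next to the ester by the Z-alkene, closes ring B by lactonisation (six-membered, loss of methanol) whereas O6 could only form a seven-membered lactone and stays as the free hydroxyl of the target.

Compound list
1 | hexa-1,5-diene | C=CCCC=C | starting material
2 | methyl acrylate | C=CC(=O)OC | starting material
3 | dimethyl (2E,6E)-octa-2,6-dienedioate | COC(=O)/C=C/CC/C=C/C(=O)OC | intermediate
4 | dimethyl (2R,2'S)-2,2'-[(2S,5R)-oxolane-2,5-diyl]bis(2-hydroxyacetate), meso, R carbinol on the S ring carbon | O[C@@H](C(=O)OC)[C@@H]1CC[C@H]([C@H](O)C(=O)OC)O1 | intermediate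
5 | (1S,1'R)-1,1'-[(2S,5R)-oxolane-2,5-diyl]di(ethane-1,2-diol), meso, S carbinol on the S ring carbon | O[C@@H](CO)[C@@H]1CC[C@H]([C@H](O)CO)O1 | intermediate
6 | bis(primary 4-methylbenzenesulfonate) of 5, meso (not isolated) | O[C@@H](COS(=O)(=O)c1ccc(C)cc1)[C@@H]2CC[C@H]([C@H](O)COS(=O)(=O)c3ccc(C)cc3)O2 | intermediate
7 | (2S,5R)-2-[(2S)-oxiran-2-yl]-5-[(2R)-oxiran-2-yl]oxolane, meso | C1O[C@@H]1[C@@H]2CC[C@H]([C@H]3CO3)O2 | intermediate
8 | (1S,1'R)-1,1'-[(2S,5R)-oxolane-2,5-diyl]di(prop-2-en-1-ol), meso, threo,threo (6R,7R,10S,11S) | O[C@@H](C=C)[C@@H]1CC[C@H]([C@H](O)C=C)O1 | intermediate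
9 | (S)-[(2R)-oxiran-2-yl]{(2R,5S)-5-[(1S)-1-hydroxyprop-2-en-1-yl]oxolan-2-yl}methanol (5R,6S,7R,10S,11S) | O[C@@H](C=C)[C@@H]1CC[C@H]([C@H](O)[C@H]2CO2)O1 | intermediate
10 | 6,11-bis-O-TBS ether of 9 (5R,6S,7R,10S,11S) | CC(C)(C)[Si](C)(C)O[C@@H](C=C)[C@@H]1CC[C@H]([C@H](O[Si](C)(C)C(C)(C)C)[C@H]2CO2)O1 | intermediate
11 | C12 aldehyde from 10, C13 removed (5R,6S,7R,10S,11R; not isolated) | CC(C)(C)[Si](C)(C)O[C@@H](C=O)[C@@H]1CC[C@H]([C@H](O[Si](C)(C)C(C)(C)C)[C@H]2CO2)O1 | intermediate
12 | C12 primary alcohol (5R,6S,7R,10S,11S) | CC(C)(C)[Si](C)(C)O[C@@H](CO)[C@@H]1CC[C@H]([C@H](O[Si](C)(C)C(C)(C)C)[C@H]2CO2)O1 | intermediate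
13 | C12 primary iodide (5R,6S,7R,10S,11R) | CC(C)(C)[Si](C)(C)O[C@@H](CI)[C@@H]1CC[C@H]([C@H](O[Si](C)(C)C(C)(C)C)[C@H]2CO2)O1 | intermediate
14 | C4/C5 epoxide with C12 methyl, 6,11-bis-O-TBS (5R,6S,7R,10S,11S) | CC(C)(C)[Si](C)(C)O[C@@H](C)[C@@H]1CC[C@H]([C@H](O[Si](C)(C)C(C)(C)C)[C@H]2CO2)O1 | intermediate
15 | methyl propiolate | C#CC(=O)OC | starting material
16 | methyl 3-lithioprop-2-ynoate (not isolated) | [Li]C#CC(=O)OC | intermediate
17 | methyl 5-hydroxy-2-ynoate, 6,11-bis-O-TBS (5R,6R,7R,10S,11S) | CC(C)(C)[Si](C)(C)O[C@@H](C)[C@@H]1CC[C@H]([C@H](O[Si](C)(C)C(C)(C)C)[C@H](O)CC#CC(=O)OC)O1 | intermediate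
18 | 5,6,11-triol ynoate (5R,6R,7R,10S,11S; not isolated) | O[C@@H](C)[C@@H]1CC[C@H]([C@H](O)[C@H](O)CC#CC(=O)OC)O1 | intermediate
19 | 5,6-O-isopropylidene ynoate, 11-OH free (5R,6S,7R,10S,11S) | O[C@@H](C)[C@@H]1CC[C@H]([C@H](OC(C)(C)O2)[C@H]2CC#CC(=O)OC)O1 | intermediate
20 | 3-(4-methoxyphenyl)prop-2-ynoic acid | COc1ccc(cc1)C#CC(=O)O | starting material
21 | 11-O-[3-(4-methoxyphenyl)propioloyl] ester of 19 | COc1ccc(cc1)C#CC(=O)O[C@@H](C)[C@@H]2CC[C@H]([C@H](OC(C)(C)O3)[C@H]3CC#CC(=O)OC)O2 | intermediate
22 | methyl (2Z)-enoate with 11-O-(Z)-4-methoxycinnamate and 5,6-acetonide | COc1ccc(cc1)/C=C\C(=O)O[C@@H](C)[C@@H]2CC[C@H]([C@H](OC(C)(C)O3)[C@H]3C/C=C\C(=O)OC)O2 | intermediate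
23 | 5,6-dihydroxy (2Z)-enoate methyl ester with 11-O-(Z)-4-methoxycinnamate (not isolated) | COc1ccc(cc1)/C=C\C(=O)O[C@@H](C)[C@@H]2CC[C@H]([C@H](O)[C@H](O)C/C=C\C(=O)OC)O2 | intermediate
24 | (1S)-1-[(2S,5R)-5-{(S)-hydroxy[(2R)-6-oxo-3,6-dihydro-2H-pyran-2-yl]methyl}oxolan-2-yl]ethyl (2Z)-3-(4-methoxyphenyl)prop-2-enoate | COc1ccc(/C=C\C(=O)O[C@@H](C)[C@@H]2CC[C@H]([C@H](O)[C@H]3CC=CC(=O)O3)O2)cc1 | target

Total steps: 15. Longest linear sequence: 15 steps (1 → 24); 2, 15 and 20 enter as purchased materials.

Steps most likely to fail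

Step 6 (key step). Oxygen transfer to a monosubstituted vinyl group is slow, and the hydroxyl–ether–hydroxyl array of 8 may chelate titanium and displace tartrate, which would erode both arm and face selectivity. Prolonged exposure may also open the terminal epoxy alcohol or let it migrate. Fallback, from 8 back to 9: both hydroxyls are acetylated (Ac2O, pyridine) to the meso diacetate F1. A lipase (Burkholderia cepacia lipase, pH 7 phosphate buffer) then hydrolyses one enantiotopic ester, expected from the usual preference of such enzymes for secondary alcohols to be the (R)-configured C6 acetate, giving the O11-monoacetate F2. Its single free allylic alcohol is epoxidised with Ti(OiPr)4/L-(+)-DIPT/TBHP as an ordinary matched secondary allylic alcohol to the epoxy alcohol acetate F3. Brief K2CO3/MeOH at 0 °C removes the acetate and returns to 9. If the enzyme showed the opposite preference, the same lipase would be used in the acylation direction on 8.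

Step 14. Two different alkynes must be reduced in one flask; over-reduction of either Z-alkene, incomplete reduction of the slower alkyne, or Z-to-E drift of the anisyl acrylate may occur. Fallback, from 19 to 22: only the ynoate of 19 is semi-hydrogenated (same catalyst) to the Z-enoate alcohol F4. Separately, 4-methoxybenzaldehyde is converted by Ando olefination with ethyl (diphenoxyphosphoryl)acetate (NaH, THF, −78 °C) into ethyl (2Z)-3-(4-methoxyphenyl)prop-2-enoate F5, and LiOH hydrolysis gives (2Z)-3-(4-methoxyphenyl)prop-2-enoic acid F6. Yamaguchi esterification of F4 with F6 (2,4,6-trichlorobenzoyl chloride, Et3N, then DMAP, toluene, 0 °C, dark) re-enters the route at 22, so the cinnamate geometry comes from an olefination and only one alkyne is hydrogenated.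

Step 2. Both alkenes of 3 are electron-poor; over-oxidation with C–C cleavage or slow second cycloaddition may lower the mass return, although the stereochemical outcome should not be affected. Fallback, from 3 to 5: i-Bu2AlH reduction gives (2E,6E)-octa-2,6-diene-1,8-diol F7 and acetylation gives the diacetate F8. Oxidative cyclisation of this electron-neutral 1,5-diene with RuCl3 (cat.)/NaIO4 (EtOAc/MeCN/H2O, 0 °C) gives the cis-oxolane diol diacetate F9, with the same suprafacial stereochemical logic. K2CO3/MeOH then delivers the tetraol 5, bypassing 4.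

Further compounds
F1 | step 6 | meso 6,11-di-O-acetate of 8 | CC(=O)O[C@@H](C=C)[C@@H]1CC[C@H]([C@H](OC(C)=O)C=C)O1
F2 | step 6 | 11-O-acetate of 8 with free (R)-C6 hydroxyl | CC(=O)O[C@@H](C=C)[C@@H]1CC[C@H]([C@H](O)C=C)O1
F3 | step 6 | 11-O-acetate of epoxy alcohol 9 | CC(=O)O[C@@H](C=C)[C@@H]1CC[C@H]([C@H](O)[C@H]2CO2)O1
F4 | step 14 | methyl (2Z)-enoate with 5,6-acetonide and free 11-OH | O[C@@H](C)[C@@H]1CC[C@H]([C@H](OC(C)(C)O2)[C@H]2C/C=C\C(=O)OC)O1
F5 | step 14 | ethyl (2Z)-3-(4-methoxyphenyl)prop-2-enoate | CCOC(=O)/C=C\c1ccc(OC)cc1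
F6 | step 14 | (2Z)-3-(4-methoxyphenyl)prop-2-enoic acid | OC(=O)/C=C\c1ccc(OC)cc1
F7 | step 2 | (2E,6E)-octa-2,6-diene-1,8-diol | OC/C=C/CC/C=C/CO
F8 | step 2 | (2E,6E)-octa-2,6-diene-1,8-diyl diacetate | CC(=O)OC/C=C/CC/C=C/COC(C)=O
F9 | step 2 | meso di(primary acetate) of tetraol 5 | O[C@@H](COC(C)=O)[C@@H]1CC[C@H]([C@H](O)COC(C)=O)O1
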